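**Retrosynthetic overview**

- The target's 2',5'-diol comes from its bis(benzyl) ether by hydrogenolysis. Rings A and B are bought, and the pyranone ring C is the only ring made.
- Ring C is opened at C4–C4a: intramolecular Friedel–Crafts acylation of the (2R,3R) 3-aryl-3-(3,5-dimethoxyphenoxy)-2-methoxypropanoic acid. The strategy rests on C4a of ring A, which sits ortho to O1, ortho to the C5 methoxy and para to the C7 methoxy; in the open 3,5-dimethoxyphenyl ether the two carbons ortho to the ether oxygen are identical, so the acyl group has only one place to go.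
- The acid's O1–C2 bond comes from a Mitsunobu inversion of a syn β-hydroxy-α-methoxy imide with 3,5-dimethoxyphenol, followed by LiOOH cleavage of the auxiliary.
- The C2–C3 bond and both stereocentres come from an Evans boron glycolate aldol of (R)-4-benzyl-3-(methoxyacetyl)oxazolidin-2-one with 2,5-bis(benzyloxy)-4-methoxybenzaldehyde; the 3-methoxy group is carried in from the start.
- The aldehyde comes from 2-methoxyhydroquinone by benzylation and Vilsmeier formylation.

Key step: step 7

Remark: the target is read as the 2R,3R (2,3-trans) isomer; flavanone numbering (O1, C2, C3, C4, C4a, C5 to C8a, primed numbers for ring B) is used for the ring system.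

**Route**

Step 1
Reactants: 1 2-methoxyhydroquinone
Product: 2 1,4-bis(benzyloxy)-2-methoxybenzene
Conditions: BnBr, K2CO3, DMF, 60 °C
Reagents that add atoms: benzyl bromide, BrCc1ccccc1
Why: Williamson etherification of both phenols by a primary benzylic bromide under carbonate base is routine and leaves the aryl methyl ether alone.

Step 2
Reactants: 2 1,4-bis(benzyloxy)-2-methoxybenzene
Product: 4 2,5-bis(benzyloxy)-4-methoxybenzaldehyde, via aryl iminium chloride 3 (not isolated)
Conditions: POCl3, DMF, 0 to 70 °C; then H2O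
Reagents that add atoms: N,N-dimethylformamide, CN(C)C=O; water, O
Why: Vilsmeier–Haack formylation puts the chloroiminium electrophile on the one ring carbon that is para to the methoxy group and ortho to a benzyloxy group (the site at which 1,2,4-trialkoxybenzenes are formylated), and water then hydrolyses iminium salt 3 to the aldehyde.

Step 3
Reactants: 5 (R)-4-benzyl-2-oxazolidinone; 6 methoxyacetyl chloride
Product: 8 (R)-4-benzyl-3-(2-methoxyacetyl)oxazolidin-2-one, via lithium oxazolidinide 7 (not isolated)
Conditions: n-BuLi, THF, −78 °C; then 6, −78 to 0 °C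
Reagents that add atoms: none
Why: N-acylation of the lithiated oxazolidinone by the acid chloride is the standard loading of an Evans auxiliary and does not touch its C4 stereocentre.

Step 4
Reactants: 8 (R)-4-benzyl-3-(2-methoxyacetyl)oxazolidin-2-one; 4 2,5-bis(benzyloxy)-4-methoxybenzaldehyde
Product: 11 (R)-4-benzyl-3-[(2R,3S)-3-[2,5-bis(benzyloxy)-4-methoxyphenyl]-3-hydroxy-2-methoxypropanoyl]oxazolidin-2-one, via Z boron enolate 9 (not isolated), via boron aldolate 10 (not isolated)
Conditions: Bu2BOTf, Et3N, CH2Cl2, −78 to 0 °C; then 4, −78 to 0 °C; then H2O2, MeOH, pH 7 buffer, 0 °C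
Reagents that add atoms: none
Why: Evans boron syn-aldol reaction, in which Z enolate 9 adds through a closed Zimmerman–Traxler chair on the enolate face away from the benzyl group of the R auxiliary, so that the methoxy-bearing carbon is set as R and the carbinol carbon as S (2,3-syn) in one operation before the boron is removed oxidatively.

Step 5
Reactants: 11 syn aldol imide (as above); 12 3,5-dimethoxyphenol
Product: 14 (R)-4-benzyl-3-[(2R,3R)-3-[2,5-bis(benzyloxy)-4-methoxyphenyl]-3-(3,5-dimethoxyphenoxy)-2-methoxypropanoyl]oxazolidin-2-one, via alkoxyphosphonium aryloxide 13 (not isolated)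
Conditions: PPh3, DIAD, toluene, 0 °C to rt
Reagents that add atoms: none
Why: Mitsunobu etherification, in which the benzylic hydroxyl becomes an oxyphosphonium leaving group and is displaced by the phenoxide of 12 (pKa about 10) in an SN2 step with inversion, so that the aryloxy carbon becomes R and the chain 2,3-anti, while the imide α-hydrogen is held in the carbonyl plane by allylic strain and resists the competing dehydration.

Step 6
Reactants: 14 anti aryl ether imide (as above)
Product: 16 (2R,3R)-3-[2,5-bis(benzyloxy)-4-methoxyphenyl]-3-(3,5-dimethoxyphenoxy)-2-methoxypropanoic acid, via lithium percarboxylate 15 (not isolated)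
Conditions: LiOH, H2O2, THF/H2O, 0 °C; then aq Na2SO3; then 1 M HCl to pH 3
Reagents that add atoms: hydrogen peroxide, OO
Why: Evans hydroperoxide cleavage, in which LiOOH attacks the exocyclic imide carbonyl selectively and is too weak a base at 0 °C to enolise the α-methoxy centre or expel the β-aryloxide, sulfite then reduces percarboxylate 15 and the auxiliary is recovered.

Step 7
Reactants: 16 (2R,3R)-3-[2,5-bis(benzyloxy)-4-methoxyphenyl]-3-(3,5-dimethoxyphenoxy)-2-methoxypropanoic acid
Product: 18 (2R,3R)-2-[2,5-bis(benzyloxy)-4-methoxyphenyl]-3,5,7-trimethoxychroman-4-one, via mixed trifluoroacetic anhydride 17 (not isolated)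
Conditions: (CF3CO)2O (1.5 equiv), CH2Cl2, 0 °C; then aq NaHCO3
Reagents that add atoms: none
Why: Intramolecular Friedel–Crafts acylation through a mixed carboxylic–trifluoroacetic anhydride, the known way from 3-aryloxypropanoic acids to chroman-4-ones: the acid exchanges with the anhydride to give 17, whose non-fluorinated acyl carbon is attacked by the ring A carbon ortho to the ether oxygen, and loss of a proton rearomatises the ring and forms C4–C4a. Ring C closes in a 6-exo-trig mode at the acyl carbon, with the ether oxygen and the two sp3 carbons as the tether. No stereocentre is formed and no bond to C2 or C3 is broken, and the 2,3-trans arrangement delivered is also the more stable one (both substituents equatorial), so C3, now α to the ketone, has no drive to epimerise. The step needs ring A to win over ring B: the attacked carbon is activated by three oxygens (ortho, ortho, para), whereas C6' of ring B has one ortho oxygen and would close a five-membered indanone. It needs no choice between the two ortho carbons of the 3,5-dimethoxyphenyl ether, since they are equivalent by symmetry. A small excess of the anhydride at 0 °C without added strong acid should spare the benzylic C–O bond and the benzyl ethers, and avoids a free α-methoxy acylium ion that could lose CO.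

Step 8
Reactants: 18 (2R,3R)-2-[2,5-bis(benzyloxy)-4-methoxyphenyl]-3,5,7-trimethoxychroman-4-one
Product: 19 (2R,3R)-2-(2,5-dihydroxy-4-methoxyphenyl)-3,5,7-trimethoxychroman-4-one (CNP0281794.1)
Conditions: H2 (1 atm), 10% Pd/C, EtOAc/MeOH, rt
Reagents that add atoms: none
Why: Catalytic hydrogenolysis of the two aryl benzyl ethers over Pd/C is neutral, leaves the aryl ketone and both stereocentres alone, and cleaves the unhindered O–CH2Ph bonds much faster than the hindered cyclic C2–O1 bond.

**Compound list**

1 | 2-methoxyhydroquinone | COc1cc(O)ccc1O | starting material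
2 | 1,4-bis(benzyloxy)-2-methoxybenzene | COc1cc(OCc2ccccc2)ccc1OCc1ccccc1 | intermediate
3 | N-[2,5-bis(benzyloxy)-4-methoxybenzylidene]-N-methylmethanaminium chloride | C[N+](C)=Cc1cc(OCc2ccccc2)c(OC)cc1OCc1ccccc1.[Cl-] | intermediate (not isolated)
4 | 2,5-bis(benzyloxy)-4-methoxybenzaldehyde | O=Cc1cc(OCc2ccccc2)c(OC)cc1OCc1ccccc1 | intermediate
5 | (R)-4-benzyl-2-oxazolidinone | O=C1N[C@H](Cc2ccccc2)CO1 | starting material
6 | methoxyacetyl chloride | COCC(=O)Cl | starting material
7 | N-lithio salt of (R)-4-benzyl-2-oxazolidinone | O=C1[N-][C@H](Cc2ccccc2)CO1.[Li+] | intermediate (not isolated)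
8 | (R)-4-benzyl-3-(2-methoxyacetyl)oxazolidin-2-one | COCC(=O)N1[C@H](Cc2ccccc2)COC1=O | intermediate
9 | (R)-4-benzyl-3-[(Z)-1-(dibutylboryloxy)-2-methoxyvinyl]oxazolidin-2-one | CO/C=C(\OB(CCCC)CCCC)N1[C@H](Cc2ccccc2)COC1=O | intermediate (not isolated)
10 | O-dibutylboryl aldolate of 11 | CCCCB(CCCC)O[C@@H](c1cc(OCc2ccccc2)c(OC)cc1OCc1ccccc1)[C@@H](OC)C(=O)N1[C@H](Cc2ccccc2)COC1=O | intermediate (not isolated)
11 | (R)-4-benzyl-3-[(2R,3S)-3-[2,5-bis(benzyloxy)-4-methoxyphenyl]-3-hydroxy-2-methoxypropanoyl]oxazolidin-2-one | O[C@@H](c1cc(OCc2ccccc2)c(OC)cc1OCc1ccccc1)[C@@H](OC)C(=O)N1[C@H](Cc2ccccc2)COC1=O | intermediate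
12 | 3,5-dimethoxyphenol | COc1cc(O)cc(OC)c1 | starting material
13 | O-triphenylphosphonio derivative of 11 as its 3,5-dimethoxyphenoxide salt | COc1cc(OC)cc([O-])c1.c1ccccc1[P+](c1ccccc1)(c1ccccc1)O[C@@H](c1cc(OCc2ccccc2)c(OC)cc1OCc1ccccc1)[C@@H](OC)C(=O)N1[C@H](Cc2ccccc2)COC1=O | intermediate (not isolated)
14 | (R)-4-benzyl-3-[(2R,3R)-3-[2,5-bis(benzyloxy)-4-methoxyphenyl]-3-(3,5-dimethoxyphenoxy)-2-methoxypropanoyl]oxazolidin-2-one | COc1cc(OC)cc(c1)O[C@H](c1cc(OCc2ccccc2)c(OC)cc1OCc1ccccc1)[C@@H](OC)C(=O)N1[C@H](Cc2ccccc2)COC1=O | intermediate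
15 | lithium (2R,3R)-3-[2,5-bis(benzyloxy)-4-methoxyphenyl]-3-(3,5-dimethoxyphenoxy)-2-methoxypropaneperoxoate | COc1cc(OC)cc(c1)O[C@H](c1cc(OCc2ccccc2)c(OC)cc1OCc1ccccc1)[C@@H](OC)C(=O)O[O-].[Li+] | intermediate (not isolated)
16 | (2R,3R)-3-[2,5-bis(benzyloxy)-4-methoxyphenyl]-3-(3,5-dimethoxyphenoxy)-2-methoxypropanoic acid (2,3-anti) | COc1cc(OC)cc(c1)O[C@H](c1cc(OCc2ccccc2)c(OC)cc1OCc1ccccc1)[C@@H](OC)C(=O)O | intermediate
17 | mixed anhydride of 16 with trifluoroacetic acid | COc1cc(OC)cc(c1)O[C@H](c1cc(OCc2ccccc2)c(OC)cc1OCc1ccccc1)[C@@H](OC)C(=O)OC(=O)C(F)(F)F | intermediate (not isolated)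
18 | (2R,3R)-2-[2,5-bis(benzyloxy)-4-methoxyphenyl]-3,5,7-trimethoxychroman-4-one (2,3-trans) | COc1cc(OC)c2c(c1)O[C@H](c1cc(OCc3ccccc3)c(OC)cc1OCc1ccccc1)[C@@H](OC)C2=O | intermediate
19 | (2R,3R)-2-(2,5-dihydroxy-4-methoxyphenyl)-3,5,7-trimethoxychroman-4-one | COc1cc(OC)c2c(c1)O[C@H](c1cc(O)c(OC)cc1O)[C@@H](OC)C2=O | target

**Step count**

Total steps: 8. Longest linear sequence: 7 steps (steps 1, 2, 4, 5, 6, 7, 8 from 2-methoxyhydroquinone); step 3 is a one-step side branch.

**Steps most likely to fail**

Step 7 (key step). Trifluoroacetic acid set free during the closure may ionise the benzylic C–O bond, which is flanked by an ortho and a para oxygen of ring B, so that the aryloxy group is lost or C2 is scrambled. Ring A may also be trifluoroacetylated before it is acylated, or ring B may be acylated at C6' to an indanone. The fallback sets out from aldol 11 and makes the same two ring C bonds in the reverse order, with an anionic acylation and no acid. Aldol 11 would be transaminated with MeNH(OMe)·HCl and AlMe3 to the Weinreb amide F1. 3,5-Dimethoxyphenol 12 would be protected with MOMCl and i-Pr2NEt as 1,3-dimethoxy-5-(methoxymethoxy)benzene F2, which n-BuLi should lithiate between the methoxymethoxy and a methoxy group to give the aryllithium F3. An excess of F3 (the first equivalent is consumed by the hydroxyl) would add to F1 at −78 °C to give the aryl ketone F4, which already holds C4–C4a. The phenolic MOM group would be removed under nearly neutral conditions (TMSOTf, 2,2'-bipyridyl, then water) to give the 2-hydroxyaryl ketone F5. An intramolecular Mitsunobu reaction (PPh3, DIAD, THF) would then close O1–C2 with inversion at the benzylic carbon and come back to the route at 18.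

Step 5. The activated β-hydroxy imide may dehydrate to the α-methoxy enimide, and partial ionisation at the electron-rich benzylic carbon may erode the inversion or let the phenol react at carbon. The fallback sets out from aldol 11 and moves the substitution to the alcohol oxidation level, where no acidic α-hydrogen is left and dehydration is closed off; ionisation at the benzylic carbon remains possible there, so this answers the elimination pathway only. LiBH4 in THF/MeOH would cleave the auxiliary reductively to the 1,3-diol F6. TBSCl and imidazole would silylate the primary hydroxyl to give the silyl ether F7. The Mitsunobu reaction with 12 (PPh3, DIAD, toluene, 0 °C) would give the inverted aryl ether F8. TBAF would free the primary alcohol F9. Dess–Martin periodinane buffered with NaHCO3 would give the aldehyde F10, used crude, and Pinnick oxidation (NaClO2, NaH2PO4, 2-methyl-2-butene) comes back to the route at acid 16.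

Step 6. Under the basic peroxide the β-aryloxide may be expelled by an E1cB elimination, or hydroxide may open the ring of the hindered imide at the endocyclic carbonyl. The fallback sets out from imide 14 and removes the auxiliary without aqueous base. Methanolysis catalysed by Sm(OTf)3 in MeOH at rt would give the methyl ester F11. Neutral hydrolysis with Me3SnOH in 1,2-dichloroethane at 80 °C comes back to the route at acid 16.

**Further compounds**

F1 | step 7 | (2R,3S)-3-[2,5-bis(benzyloxy)-4-methoxyphenyl]-3-hydroxy-N,2-dimethoxy-N-methylpropanamide | O[C@@H](c1cc(OCc2ccccc2)c(OC)cc1OCc1ccccc1)[C@@H](OC)C(=O)N(C)OC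
F2 | step 7 | 1,3-dimethoxy-5-(methoxymethoxy)benzene | COCOc1cc(OC)cc(OC)c1
F3 | step 7 | [2,4-dimethoxy-6-(methoxymethoxy)phenyl]lithium | [Li]c1c(OC)cc(OC)cc1OCOC
F4 | step 7 | (2R,3S)-3-[2,5-bis(benzyloxy)-4-methoxyphenyl]-1-[2,4-dimethoxy-6-(methoxymethoxy)phenyl]-3-hydroxy-2-methoxypropan-1-one | O[C@@H](c1cc(OCc2ccccc2)c(OC)cc1OCc1ccccc1)[C@@H](OC)C(=O)c1c(OCOC)cc(OC)cc1OC
F5 | step 7 | (2R,3S)-3-[2,5-bis(benzyloxy)-4-methoxyphenyl]-3-hydroxy-1-(2-hydroxy-4,6-dimethoxyphenyl)-2-methoxypropan-1-one | O[C@@H](c1cc(OCc2ccccc2)c(OC)cc1OCc1ccccc1)[C@@H](OC)C(=O)c1c(O)cc(OC)cc1OC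
F6 | step 5 | (1S,2S)-1-[2,5-bis(benzyloxy)-4-methoxyphenyl]-2-methoxypropane-1,3-diol | O[C@@H](c1cc(OCc2ccccc2)c(OC)cc1OCc1ccccc1)[C@@H](OC)CO
F7 | step 5 | (1S,2S)-1-[2,5-bis(benzyloxy)-4-methoxyphenyl]-3-[(tert-butyldimethylsilyl)oxy]-2-methoxypropan-1-ol | O[C@@H](c1cc(OCc2ccccc2)c(OC)cc1OCc1ccccc1)[C@@H](OC)CO[Si](C)(C)C(C)(C)C
F8 | step 5 | tert-butyl{[(2S,3R)-3-[2,5-bis(benzyloxy)-4-methoxyphenyl]-3-(3,5-dimethoxyphenoxy)-2-methoxypropyl]oxy}dimethylsilane | COc1cc(OC)cc(c1)O[C@H](c1cc(OCc2ccccc2)c(OC)cc1OCc1ccccc1)[C@@H](OC)CO[Si](C)(C)C(C)(C)C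
F9 | step 5 | (2S,3R)-3-[2,5-bis(benzyloxy)-4-methoxyphenyl]-3-(3,5-dimethoxyphenoxy)-2-methoxypropan-1-ol | COc1cc(OC)cc(c1)O[C@H](c1cc(OCc2ccccc2)c(OC)cc1OCc1ccccc1)[C@@H](OC)CO
F10 | step 5 | (2R,3R)-3-[2,5-bis(benzyloxy)-4-methoxyphenyl]-3-(3,5-dimethoxyphenoxy)-2-methoxypropanal | COc1cc(OC)cc(c1)O[C@H](c1cc(OCc2ccccc2)c(OC)cc1OCc1ccccc1)[C@@H](OC)C=O
F11 | step 6 | methyl (2R,3R)-3-[2,5-bis(benzyloxy)-4-methoxyphenyl]-3-(3,5-dimethoxyphenoxy)-2-methoxypropanoate | COc1cc(OC)cc(c1)O[C@H](c1cc(OCc2ccccc2)c(OC)cc1OCc1ccccc1)[C@@H](OC)C(=O)OC
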